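**Strategy.** The route rests on disconnecting the tetrasubstituted C1=C15 alkene of the 2,5-dihydrofuran (O, C2, C1, C15, C16) that is fused to the 14-membered carbocycle at C1–C2. One ring-closing metathesis joins two 1,1-disubstituted alkenes, the exocyclic C1 methylene and the 2-(acetoxymethyl)allyl ether on O–C2. It forges the five-membered ring and gives the target directly. Its precursor is the (2R,7R,8R)-epoxy macrocycle with both E-trisubstituted ring alkenes in place. That macrocycle is built from farnesol by a site-selective Shi epoxidation, an asymmetric Morita–Baylis–Hillman reaction that sets C2, and a nickel-mediated allyl–allyl ring closure.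

Key step: step 15

Remark: cembrane numbering is used throughout (farnesol C1–C12 become C2–C13; C14, C1 and the exocyclic CH2 come from the acrylate; C15–C17 from 3-chloro-2-(chloromethyl)prop-1-ene). Target and metathesis precursor were re-derived atom by atom: both are (2R,7R,8R) with 3E,11E alkenes, so no structural correction was needed.
Assumption: the D-fructose-derived ketone gives the (R,R)-epoxide from E-trisubstituted alkenes, and β-isocupreidine (made from quinidine, not counted) gives the (R)-carbinol from enals.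

Step 1
Reactants: 1 (2E,6E)-farnesol
Product: 2 (2E,6E)-farnesyl acetate
Conditions: Ac2O, Et3N, DMAP (cat.), CH2Cl2, 0 °C → rt
Reagents that add atoms: acetic anhydride, CC(=O)OC(C)=O
Why: O-Acylation (esterification) of the primary allylic alcohol is routine; the acetate masks the future C2 oxygen and makes the neighbouring C3=C4 alkene electron-poor for steps 2 and 4.

Step 2
Reactants: 2 (2E,6E)-farnesyl acetate
Product: 3 (2E,6E,10E)-12-hydroxyfarnesyl acetate
Conditions: SeO2 (cat.), t-BuOOH, salicylic acid (cat.), CH2Cl2, rt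
Reagents that add atoms: tert-butyl hydroperoxide, CC(C)(C)OO (oxygen source, relayed by catalytic selenium dioxide, O=[Se]=O)
Why: SeO2-catalysed allylic oxidation (ene reaction, then [2,3]-sigmatropic shift) should attack the (E)-methyl of the terminal, most electron-rich trisubstituted alkene and give the (E)-allylic alcohol whose CH2OH is the future C13.

Step 3
Reactants: 3 (2E,6E,10E)-12-hydroxyfarnesyl acetate
Product: 4 (2E,6E,10E)-12-(pivaloyloxy)farnesyl acetate
Conditions: PivCl, pyridine, DMAP (cat.), CH2Cl2, 0 °C → rt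
Reagents that add atoms: pivaloyl chloride, CC(C)(C)C(=O)Cl
Why: O-Acylation with an acid chloride gives a pivalate that is orthogonal to the acetate and makes the C11=C12 alkene electron-poor as well.

Step 4
Reactants: 4 (2E,6E,10E)-12-(pivaloyloxy)farnesyl acetate
Product: 5 (2E,6R,7R,10E)-6,7-epoxy-12-(pivaloyloxy)farnesyl acetate (the epoxide is C7–C8 of the cembrane)
Conditions: 1,2:4,5-di-O-isopropylidene-β-D-erythro-2,3-hexodiulo-2,6-pyranose (D-fructose-derived Shi ketone, 0.3 equiv), KHSO5 (as 2KHSO5·KHSO4·K2SO4), K2CO3, Bu4NHSO4, MeCN/CH2(OMe)2/aq. Na2B4O7 buffer, 0 °C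
Reagents that add atoms: potassium peroxymonosulfate, [K+].[O-]S(=O)(=O)OO
Why: Shi asymmetric epoxidation: the electrophilic ketone-derived dioxirane (the active form of the catalyst) should select the one alkene that carries no allylic acyloxy group and, through its spiro transition state, deliver oxygen to the face of this E-trisubstituted alkene that gives the (R,R)-epoxide (reagent control).

Step 5
Reactants: 5 (2E,6R,7R,10E)-6,7-epoxy-12-(pivaloyloxy)farnesyl acetate
Product: 6 (2E,6R,7R,10E)-6,7-epoxy-12-(pivaloyloxy)farnesol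
Conditions: K2CO3 (cat.), MeOH, 0 °C
Reagents that add atoms: none
Why: Carbonate-catalysed transesterification (methanolysis) cleaves the unhindered acetate far faster than the pivalate, and a trisubstituted epoxide is inert to these conditions.

Step 6
Reactants: 6 (2E,6R,7R,10E)-6,7-epoxy-12-(pivaloyloxy)farnesol
Product: 7 (2E,6R,7R,10E)-6,7-epoxy-12-(pivaloyloxy)farnesal
Conditions: MnO2, CH2Cl2, rt
Reagents that add atoms: none
Why: Chemoselective allylic oxidation by MnO2 gives the (E)-enal (aldehyde carbon = C2) without touching the epoxide, the pivalate or the other alkenes.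

Step 7
Reactants: 7 (2E,6R,7R,10E)-6,7-epoxy-12-(pivaloyloxy)farnesal; 8 1,1,1,3,3,3-hexafluoropropan-2-yl acrylate
Product: 9 hexafluoroisopropyl (3R,4E,8R,9R,12E)-8,9-epoxy-3-hydroxy-5,9,13-trimethyl-2-methylidene-14-(pivaloyloxy)tetradeca-4,12-dienoate (carbinol carbon = cembrane C2, R)
Conditions: 8 (1.5 equiv), β-isocupreidine (0.2 equiv), DMF, −55 °C
Reagents that add atoms: 1,1,1,3,3,3-hexafluoropropan-2-yl acrylate (8), C=CC(=O)OC(C(F)(F)F)C(F)(F)F
Why: Asymmetric Morita–Baylis–Hillman reaction: the quinuclidine nitrogen adds to the activated acrylate, the enolate adds to the aldehyde, and the phenolic hydroxyl of the catalyst is expected to steer the addition to the (R)-carbinol at C2, as with other (E)-enals, while epoxide and pivalate are inert to the tertiary amine.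

Step 8
Reactants: 9 Morita–Baylis–Hillman adduct
Product: 10 3-O-tert-butyldimethylsilyl ether of 9 (C2–OTBS)
Conditions: TBSOTf, 2,6-lutidine, CH2Cl2, −78 °C
Reagents that add atoms: tert-butyldimethylsilyl trifluoromethanesulfonate, C[Si](C)(OS(=O)(=O)C(F)(F)F)C(C)(C)C
Why: Silyl ether formation with a silyl triflate and a hindered base protects the only hydroxyl; at −78 °C the epoxide should not be activated.

Step 9
Reactants: 10 silyl ether
Product: 11 (2E,6R,7R,10E,12R)-12-(tert-butyldimethylsilyloxy)-6,7-epoxy-2,6,10-trimethyl-13-methylidenetetradeca-2,10-diene-1,14-diol (C13–OH and C14–OH free)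
Conditions: i-Bu2AlH (excess), CH2Cl2, −78 °C; aq. Rochelle salt work-up
Reagents that add atoms: none
Why: Hydride reduction: i-Bu2AlH reduces the activated acrylate ester in 1,2-fashion to the C14 allylic alcohol and cleaves the pivalate to the C13 alcohol in the same operation, at a temperature at which epoxide and silyl ether are stable.

Step 10
Reactants: 11 diol
Product: 12 (2E,6R,7R,10E,12R)-1,14-dibromo-12-(tert-butyldimethylsilyloxy)-6,7-epoxy-2,6,10-trimethyl-13-methylidenetetradeca-2,10-diene (C13–Br and C14–Br)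
Conditions: CBr4, PPh3, 2,6-lutidine, CH2Cl2, −20 → 0 °C
Reagents that add atoms: carbon tetrabromide, BrC(Br)(Br)Br
Why: Appel reaction: both primary allylic alcohols are activated by PPh3/CBr4 and displaced by bromide in SN2 fashion without allylic transposition, while the only secondary oxygen is masked as its silyl ether.

Step 11
Reactants: 12 bis(allylic) dibromide
Product: 13 (2R,7R,8R,3E,11E)-2-(tert-butyldimethylsilyloxy)-7,8-epoxy-4,8,12-trimethyl-1-methylidenecyclotetradeca-3,11-diene
Conditions: Ni(CO)4 (excess), N-methylpyrrolidone, 50 °C, syringe-pump addition of 12 (high dilution)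
Reagents that add atoms: none
Why: Nickel-mediated reductive allyl–allyl coupling: zerovalent nickel inserts into an allylic C–Br bond and couples it with the second allylic bromide, joining C13 to C14; the 2-substituted allyl unit has two equivalent CH2 termini and the other unit bonds at its primary carbon, so the unstrained 14-membered 1,5-diene with the E-C11=C12 alkene should be the main product.

Step 12
Reactants: 13 macrocyclic silyl ether
Product: 14 (2R,7R,8R,3E,11E)-7,8-epoxy-4,8,12-trimethyl-1-methylidenecyclotetradeca-3,11-dien-2-ol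
Conditions: Bu4NF, THF, 0 °C → rt
Reagents that add atoms: none
Why: Fluoride-induced cleavage of the silyl ether (Si–F bond formation) frees the C2 alcohol without touching the epoxide or the alkenes.

Step 13
Reactants: 14 macrocyclic allylic alcohol; 15 3-chloro-2-(chloromethyl)prop-1-ene
Product: 17 2-O-[2-(chloromethyl)prop-2-en-1-yl] ether of 14, via sodium alkoxide 16 (not isolated)
Conditions: NaH, THF/DMF, 0 °C; then 15 (5 equiv), Bu4NI (cat.), 0 °C → rt
Reagents that add atoms: 3-chloro-2-(chloromethyl)prop-1-ene (15), ClCC(=C)CCl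
Why: Williamson ether synthesis: alkoxide 16 displaces one chloride of the symmetrical bis-allylic electrophile, used in excess so that it reacts once; this avoids the acyl transfer that an acetoxy-bearing allyl halide would invite under base, and C2 keeps its configuration because only the O–H bond is broken.

Step 14
Reactants: 17 2-(chloromethyl)allyl ether
Product: 18 2-O-[2-(acetoxymethyl)prop-2-en-1-yl] ether of 14 (metathesis precursor)
Conditions: CsOAc, DMF, 50 °C
Reagents that add atoms: caesium acetate, [Cs+].CC(=O)[O-]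
Why: SN2 displacement of the primary allylic chloride by acetate in a dipolar aprotic solvent; direct and allylic (SN2′) attack on the symmetrical 2-substituted allyl unit give the same acetate.

Step 15
Reactants: 18 metathesis precursor
Product: 19 lobophynin B
Conditions: RuCl2(1,3-di-o-tolylimidazolidin-2-ylidene)(=CH-C6H4-2-OiPr) (10–20 mol %, in portions), 1,4-benzoquinone (cat.), toluene (0.005 M), 80 °C, argon sparge
Reagents that add atoms: none
Why: Ring-closing olefin metathesis: the ruthenium alkylidene engages one 1,1-disubstituted alkene, the new alkylidene adds across the other through a ruthenacyclobutane, and cycloreversion releases ethylene and the C1=C15 alkene. The closest known reaction type is ring-closing metathesis of bis(2-substituted allyl) ethers to tetrasubstituted 2,5-dihydrofurans with ruthenium catalysts carrying N-o-tolyl carbene ligands, whose small aryl groups leave room for the crowded metallacycle. The one ring closed is the five-membered dihydrofuran (O, C2, C1, C15, C16), formed from a 1,6-diene in the ring-closing metathesis mode on the preformed macrocycle. No stereocentre is created; C2, C7 and C8 are spectators and C2 cannot epimerise under these neutral conditions. The step needs chemoselectivity for the two 1,1-disubstituted alkenes over the trisubstituted C3=C4 and C11=C12 ring alkenes, which their higher substitution and the fast five-ring closure should secure, while removal of ethylene drives the reaction. Allylic acetate and epoxide are tolerated by the ruthenium carbene, and the benzoquinone suppresses hydride-induced alkene migration.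

**Compound list**

1 | (2E,6E)-farnesol | CC(C)=CCC/C(C)=C/CC/C(C)=C/CO | starting material
2 | (2E,6E)-farnesyl acetate | CC(C)=CCC/C(C)=C/CC/C(C)=C/COC(C)=O | intermediate
3 | (2E,6E,10E)-12-hydroxyfarnesyl acetate | OC/C(C)=C/CC/C(C)=C/CC/C(C)=C/COC(C)=O | intermediate
4 | (2E,6E,10E)-12-(pivaloyloxy)farnesyl acetate | CC(C)(C)C(=O)OC/C(C)=C/CC/C(C)=C/CC/C(C)=C/COC(C)=O | intermediate
5 | (2E,6R,7R,10E)-6,7-epoxy-12-(pivaloyloxy)farnesyl acetate | CC(C)(C)C(=O)OC/C(C)=C/CC[C@@]1(C)O[C@@H]1CC/C(C)=C/COC(C)=O | intermediate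
6 | (2E,6R,7R,10E)-6,7-epoxy-12-(pivaloyloxy)farnesol | CC(C)(C)C(=O)OC/C(C)=C/CC[C@@]1(C)O[C@@H]1CC/C(C)=C/CO | intermediate
7 | (2E,6R,7R,10E)-6,7-epoxy-12-(pivaloyloxy)farnesal | CC(C)(C)C(=O)OC/C(C)=C/CC[C@@]1(C)O[C@@H]1CC/C(C)=C/C=O | intermediate
8 | 1,1,1,3,3,3-hexafluoropropan-2-yl acrylate | C=CC(=O)OC(C(F)(F)F)C(F)(F)F | starting material
9 | hexafluoroisopropyl (3R,4E,8R,9R,12E)-8,9-epoxy-3-hydroxy-5,9,13-trimethyl-2-methylidene-14-(pivaloyloxy)tetradeca-4,12-dienoate | CC(C)(C)C(=O)OC/C(C)=C/CC[C@@]1(C)O[C@@H]1CC/C(C)=C/[C@@H](O)C(=C)C(=O)OC(C(F)(F)F)C(F)(F)F | intermediate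
10 | 3-O-tert-butyldimethylsilyl ether of 9 | CC(C)(C)C(=O)OC/C(C)=C/CC[C@@]1(C)O[C@@H]1CC/C(C)=C/[C@@H](O[Si](C)(C)C(C)(C)C)C(=C)C(=O)OC(C(F)(F)F)C(F)(F)F | intermediate
11 | (2E,6R,7R,10E,12R)-12-(tert-butyldimethylsilyloxy)-6,7-epoxy-2,6,10-trimethyl-13-methylidenetetradeca-2,10-diene-1,14-diol | OC/C(C)=C/CC[C@@]1(C)O[C@@H]1CC/C(C)=C/[C@@H](O[Si](C)(C)C(C)(C)C)C(=C)CO | intermediate
12 | (2E,6R,7R,10E,12R)-1,14-dibromo-12-(tert-butyldimethylsilyloxy)-6,7-epoxy-2,6,10-trimethyl-13-methylidenetetradeca-2,10-diene | BrC/C(C)=C/CC[C@@]1(C)O[C@@H]1CC/C(C)=C/[C@@H](O[Si](C)(C)C(C)(C)C)C(=C)CBr | intermediate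
13 | (2R,7R,8R,3E,11E)-2-(tert-butyldimethylsilyloxy)-7,8-epoxy-4,8,12-trimethyl-1-methylidenecyclotetradeca-3,11-diene | CC(C)(C)[Si](C)(C)O[C@@H]1/C=C(\C)CC[C@H]2O[C@]2(C)CC/C=C(\C)CCC1=C | intermediate
14 | (2R,7R,8R,3E,11E)-7,8-epoxy-4,8,12-trimethyl-1-methylidenecyclotetradeca-3,11-dien-2-ol | O[C@@H]1/C=C(\C)CC[C@H]2O[C@]2(C)CC/C=C(\C)CCC1=C | intermediate
15 | 3-chloro-2-(chloromethyl)prop-1-ene | ClCC(=C)CCl | starting material
16 | sodium alkoxide of 14 | [Na+].[O-][C@@H]1/C=C(\C)CC[C@H]2O[C@]2(C)CC/C=C(\C)CCC1=C | intermediate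
17 | 2-O-[2-(chloromethyl)prop-2-en-1-yl] ether of 14 | ClCC(=C)CO[C@@H]1/C=C(\C)CC[C@H]2O[C@]2(C)CC/C=C(\C)CCC1=C | intermediate
18 | 2-O-[2-(acetoxymethyl)prop-2-en-1-yl] ether of 14 (metathesis precursor) | CC(=O)OCC(=C)CO[C@@H]1/C=C(\C)CC[C@H]2O[C@]2(C)CC/C=C(\C)CCC1=C | intermediate
19 | lobophynin B | CC(=O)OCC1=C2CC/C(C)=C/CC[C@@]3(C)O[C@@H]3CC/C(C)=C/[C@H]2OC1 | target

**Step count.** Total: 15 steps. Longest linear sequence: 15 steps (1 → 19).

**Steps most likely to fail, with fallbacks**

**Step 15 (key metathesis).** Neither hindered 1,1-disubstituted alkene may load onto ruthenium before the catalyst decomposes, so the diene would be recovered or its alkenes would migrate.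

Fallback: relay ring-closing metathesis, which moves catalyst loading to an unhindered terminal alkene. It sets out from 14 and comes back at 19.
- Wittig olefination of 1,3-dichloroacetone with the ylide from (hex-5-en-1-yl)triphenylphosphonium bromide (n-BuLi, THF, −78 °C) should give the relay bis-electrophile 1-chloro-2-(chloromethyl)octa-2,7-diene F1.
- Williamson alkylation of 14 (NaH, Bu4NI, DMF) with excess F1 gives the relay chloro ether F2. It forms as an E/Z mixture at the new trisubstituted alkene, which is of no consequence.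
- CsOAc in DMF converts F2 into the relay acetate F3.
- With the same ruthenium catalyst, loading on the terminal alkene and expulsion of cyclopentene place the metal on C15 as a disubstituted alkylidene next to C1=CH2. Only the five-ring closure then remains, and it gives 19.

**Step 11 (nickel macrocyclisation).** Intermolecular coupling may give oligomers, and syn/anti equilibration of the allylnickel terminus may scramble the C11=C12 geometry.

Fallback: close the ring at C1–C2 by a Nozaki–Hiyama–Kishi reaction, after the C13–C14 bond has been made by SN2 alkylation. It sets out from 6 and comes back at 14.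
- Alcohol 6 is silylated (TBSCl, imidazole, DMF) to the silyl ether F4.
- i-Bu2AlH removes the pivalate to give the C13 alcohol F5, and Appel bromination gives the allylic bromide F6.
- Alkylation of the lithium enolate of acetone (LiN(i-Pr)2, excess acetone, THF, −78 °C) forms C13–C14 with retention of the E-alkene and gives the methyl ketone F7.
- Its kinetic enolate (KN(SiMe3)2, PhNTf2, −78 °C) is trapped as the 2-triflyloxy-1-alkene F8.
- Buffered desilylation (Bu4NF, AcOH) gives the allylic alcohol F9, and MnO2 gives the enal F10.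
- Macrocyclisation (CrCl2, catalytic NiCl2, DMF, high dilution) joins C1 to C2 and delivers 14 together with its C2 epimer F11.
- The mixture is converged by Dess–Martin oxidation to the cross-conjugated dienone F12 and Corey–Bakshi–Shibata reduction with the (S)-methyl oxazaborolidine and catecholborane. This should return (2R)-14 if the α-branched C1 alkenyl arm acts as the larger group.

**Step 7 (asymmetric Morita–Baylis–Hillman).** Addition to the β,β-disubstituted enal may be too slow, with loss of enantioselectivity and diversion to dioxanone by-products.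

Fallback: auxiliary-controlled aldol addition followed by sulfoxide elimination. It sets out from 7 and comes back at 11.
- The dibutylboron enolate of (S)-4-benzyl-3-[3-(phenylsulfanyl)propanoyl]oxazolidin-2-one F13 (Bu2BOTf, i-Pr2NEt, CH2Cl2, −78 °C) adds to 7 in an Evans syn-aldol reaction to give the aldol adduct F14, with the (2R)-carbinol set by the auxiliary.
- Silylation (TBSOTf, 2,6-lutidine) gives the silyl ether F15.
- LiBH4 removes the auxiliary to give the primary alcohol F16 (the future C14–OH).
- NaIO4 oxidises the sulfide to the sulfoxide F17.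
- Thermal syn-elimination (toluene, 110 °C, CaCO3) creates the C1 methylene in the allylic alcohol F18.
- i-Bu2AlH then cleaves the pivalate, and the fallback rejoins the route at 11.

**Further compounds**

F1 | step 15 | 1-chloro-2-(chloromethyl)octa-2,7-diene | ClCC(CCl)=CCCCC=C
F2 | step 15 | relay chloro ether: 2-O-[2-(chloromethyl)octa-2,7-dien-1-yl] ether of 14 (E/Z mixture) | ClCC(=CCCCC=C)CO[C@@H]1/C=C(\C)CC[C@H]2O[C@]2(C)CC/C=C(\C)CCC1=C
F3 | step 15 | relay acetate: 2-O-[2-(acetoxymethyl)octa-2,7-dien-1-yl] ether of 14 (E/Z mixture) | CC(=O)OCC(=CCCCC=C)CO[C@@H]1/C=C(\C)CC[C@H]2O[C@]2(C)CC/C=C(\C)CCC1=C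
F4 | step 11 | tert-butyldimethylsilyl ether of 6 | CC(C)(C)C(=O)OC/C(C)=C/CC[C@@]1(C)O[C@@H]1CC/C(C)=C/CO[Si](C)(C)C(C)(C)C
F5 | step 11 | C13 alcohol (pivalate removed from F4) | OC/C(C)=C/CC[C@@]1(C)O[C@@H]1CC/C(C)=C/CO[Si](C)(C)C(C)(C)C
F6 | step 11 | C13 allylic bromide | BrC/C(C)=C/CC[C@@]1(C)O[C@@H]1CC/C(C)=C/CO[Si](C)(C)C(C)(C)C
F7 | step 11 | methyl ketone (C1 carbonyl, C13–C14 bond formed) | CC(=O)CC/C(C)=C/CC[C@@]1(C)O[C@@H]1CC/C(C)=C/CO[Si](C)(C)C(C)(C)C
F8 | step 11 | 2-triflyloxy-1-alkene (C1 enol triflate) | C=C(OS(=O)(=O)C(F)(F)F)CC/C(C)=C/CC[C@@]1(C)O[C@@H]1CC/C(C)=C/CO[Si](C)(C)C(C)(C)C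
F9 | step 11 | allylic alcohol carrying the enol triflate | C=C(OS(=O)(=O)C(F)(F)F)CC/C(C)=C/CC[C@@]1(C)O[C@@H]1CC/C(C)=C/CO
F10 | step 11 | enal carrying the enol triflate | C=C(OS(=O)(=O)C(F)(F)F)CC/C(C)=C/CC[C@@]1(C)O[C@@H]1CC/C(C)=C/C=O
F11 | step 11 | (2S)-epimer of 14 | O[C@H]1/C=C(\C)CC[C@H]2O[C@]2(C)CC/C=C(\C)CCC1=C
F12 | step 11 | (7R,8R,3E,11E)-7,8-epoxy-4,8,12-trimethyl-1-methylidenecyclotetradeca-3,11-dien-2-one | O=C1/C=C(\C)CC[C@H]2O[C@]2(C)CC/C=C(\C)CCC1=C
F13 | step 7 | (S)-4-benzyl-3-[3-(phenylsulfanyl)propanoyl]oxazolidin-2-one | O=C1OC[C@H](Cc2ccccc2)N1C(=O)CCSc3ccccc3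
F14 | step 7 | Evans syn-aldol adduct of 7 (C2 R, C1 S) | CC(C)(C)C(=O)OC/C(C)=C/CC[C@@]1(C)O[C@@H]1CC/C(C)=C/[C@@H](O)[C@H](CSc2ccccc2)C(=O)N3[C@@H](Cc4ccccc4)COC3=O
F15 | step 7 | C2 tert-butyldimethylsilyl ether of F14 | CC(C)(C)C(=O)OC/C(C)=C/CC[C@@]1(C)O[C@@H]1CC/C(C)=C/[C@@H](O[Si](C)(C)C(C)(C)C)[C@H](CSc2ccccc2)C(=O)N3[C@@H](Cc4ccccc4)COC3=O
F16 | step 7 | primary alcohol after removal of the auxiliary | CC(C)(C)C(=O)OC/C(C)=C/CC[C@@]1(C)O[C@@H]1CC/C(C)=C/[C@@H](O[Si](C)(C)C(C)(C)C)[C@H](CSc2ccccc2)CO
F17 | step 7 | sulfoxide of F16 (mixture at sulfur) | CC(C)(C)C(=O)OC/C(C)=C/CC[C@@]1(C)O[C@@H]1CC/C(C)=C/[C@@H](O[Si](C)(C)C(C)(C)C)[C@H](CS(=O)c2ccccc2)CO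
F18 | step 7 | C14 allylic alcohol with C1 methylene and C13 pivalate | CC(C)(C)C(=O)OC/C(C)=C/CC[C@@]1(C)O[C@@H]1CC/C(C)=C/[C@@H](O[Si](C)(C)C(C)(C)C)C(=C)CO
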